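**Retrosynthetic overview**
1. The last event is cleavage of a tertiary O–SiMe3 group. Before it, one anionic relay step joins naphthalene-1,8-diol to an open 5-[(Z)-β-silylacryloyl]-6-alkynoate-9-hydroxyphenalenone and closes three rings in this order: the five-membered ring fused to the phenalenone, the cyclopentenone, and the 1,3-dioxine (spiroketal) ring.
2. Enabling feature: in the cis-bicyclo[3.3.0]octenone the ring-fusion CH lies between the cyclopentenone C=O, the spiroketal carbon (a β,β-dioxy ketone, i.e. the double oxa-Michael adduct of an alkynoate) and the C–OH carbon (a β-hydroxy ketone, i.e. an aldol bond). The C–OH oxygen also stands 1,4 to the enone α-CH across a cis C=C, so silicon can pass from that carbon to oxygen and the freed vinyl anion can take the acyl carbon.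
3. The open precursor comes from 6-bromo-9-hydroxy-1-oxophenalene-5-carbaldehyde. The CHO becomes the (Z)-β-silyl enone (alkynylation, syn-hydrogenation, oxidation) and the C–Br bond takes a chiral propiolate (Sonogashira).
4. The bromo aldehyde comes from 1,8-dimethoxynaphthalene by peri-annulation with a C3 acyl unit (third six-membered ring), bromoformylation, and demethylation/dehydrogenation. Both naphthalene units of the target therefore stem from naphthalene-1,8-diol.

Key step: step 11

Assumption: the two tautomers of each unsymmetrical 9-hydroxyphenalenone interconvert fast, so each is drawn as one tautomer, and the 8-phenylmenthyl ester is taken to follow the usual shielding model (C–C bond formation on the face away from the phenyl ring, potassium-bridged closed transition state); its hand is fixed in a first screen.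

**Step 1**
Reactants: 1 naphthalene-1,8-diol
Product: 2 1,8-dimethoxynaphthalene
Conditions: MeI (2.5 equiv), K2CO3, acetone, reflux
Reagents that add atoms: iodomethane, CI
Why: A double Williamson ether synthesis masks both phenols for the Lewis-acid steps.

**Step 2**
Reactants: 2 1,8-dimethoxynaphthalene; 3 3-chloropropanoyl chloride
Product: 4 3-chloro-1-(4,5-dimethoxynaphthalen-1-yl)propan-1-one
Conditions: AlCl3 (1.1 equiv), CH2Cl2, 0 °C
Reagents that add atoms: none
Why: Friedel–Crafts acylation should go para to a methoxy group (C4), the most activated and least hindered position of the symmetrical diether.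

**Step 3**
Reactants: 4 3-chloro-1-(4,5-dimethoxynaphthalen-1-yl)propan-1-one
Product: 5 6,7-dimethoxy-2,3-dihydro-1H-phenalen-1-one
Conditions: TfOH (3 equiv), 1,2-dichloroethane, 50 °C
Reagents that add atoms: none
Why: Loss of HCl gives the aryl vinyl ketone, whose protonated form should undergo an intramolecular Friedel–Crafts (conjugate) alkylation at the peri position, which is para to the second methoxy group whereas the ortho position is only meta-activated.

**Step 4**
Reactants: 5 6,7-dimethoxy-2,3-dihydro-1H-phenalen-1-one
Product: 6 3-bromo-6,7-dimethoxy-1H-phenalene-2-carbaldehyde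
Conditions: PBr3, DMF, CHCl3, 0 → 60 °C; then H2O
Reagents that add atoms: phosphorus tribromide, BrP(Br)Br; N,N-dimethylformamide, CN(C)C=O; water, O
Why: Vilsmeier–Haack–Arnold bromoformylation of an enolisable aryl ketone, well known for 6-methoxy-1-tetralone, puts the halogen on the former carbonyl carbon and the formyl group on the α-carbon and so fixes the 1,2-relationship of the two future side arms.

**Step 5**
Reactants: 6 3-bromo-6,7-dimethoxy-1H-phenalene-2-carbaldehyde
Product: 8 6-bromo-9-hydroxy-1-oxo-1H-phenalene-5-carbaldehyde, via dihydroxyphenalene 7 (not isolated)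
Conditions: BBr3 (2.5 equiv), CH2Cl2, −78 → 0 °C; H2O; then DDQ (1.05 equiv), THF, 0 °C
Reagents that add atoms: none
Why: Lewis-acid ether cleavage frees the peri-diol, and quinone dehydrogenation (hydride from the doubly benzylic CH2, proton from O–H) should give the 9-hydroxyphenalenone without a regiochemical issue, because both oxygens are free and the product tautomers are one compound.

**Step 6**
Reactants: 8 6-bromo-9-hydroxy-1-oxo-1H-phenalene-5-carbaldehyde; 9 ethynyltrimethylsilane
Product: 10 6-bromo-9-hydroxy-5-[1-hydroxy-3-(trimethylsilyl)prop-2-yn-1-yl]-1H-phenalen-1-one (racemic)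
Conditions: 9 (2.5 equiv), n-BuLi (2.4 equiv), THF, −78 °C; then 8, −78 → −30 °C; aq NH4Cl
Reagents that add atoms: none
Why: This is a 1,2-addition of a lithium acetylide to the aryl aldehyde, in which the first equivalent turns the acidic 9-OH into the delocalised phenalenolate that shields the enone part, and the new stereocentre is erased in step 8.

**Step 7**
Reactants: 10 (propargylic alcohol)
Product: 11 6-bromo-9-hydroxy-5-[(2Z)-1-hydroxy-3-(trimethylsilyl)prop-2-en-1-yl]-1H-phenalen-1-one (racemic)
Conditions: H2 (1 atm), Lindlar catalyst, quinoline, EtOAc, rt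
Reagents that add atoms: none
Why: Lindlar semihydrogenation adds H2 syn to the silyl alkyne and so sets the Z geometry that places silicon cis to the carbinol carbon.

**Step 8**
Reactants: 11 (Z-allylic alcohol)
Product: 12 6-bromo-9-hydroxy-5-[(2Z)-3-(trimethylsilyl)prop-2-enoyl]-1H-phenalen-1-one
Conditions: Dess–Martin periodinane (1.2 equiv), pyridine, CH2Cl2, 0 °C, dark
Reagents that add atoms: none
Why: Dess–Martin oxidation of the allylic, benzylic alcohol under buffered, non-nucleophilic conditions should preserve the Z geometry of the enone.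

**Step 9**
Reactants: 13 8-phenylmenthol, 5-methyl-2-(2-phenylpropan-2-yl)cyclohexan-1-ol, of the enantiomeric series that gives 19; 14 propiolic acid
Product: 15 8-phenylmenthyl prop-2-ynoate
Conditions: TsOH·H2O (cat.), toluene, reflux, Dean–Stark
Reagents that add atoms: none
Why: Acid-catalysed Fischer esterification with azeotropic removal of water does not touch the three stereocentres of the auxiliary.

**Step 10**
Reactants: 12 (bromo Z-enone); 15 (chiral propiolate)
Product: 16 8-phenylmenthyl 3-{9-hydroxy-1-oxo-5-[(2Z)-3-(trimethylsilyl)prop-2-enoyl]-1H-phenalen-6-yl}prop-2-ynoate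
Conditions: PdCl2(PPh3)2 (5 mol %), CuI (10 mol %), K2CO3 (3 equiv), THF, 50 °C, dark
Reagents that add atoms: none
Why: In this Sonogashira coupling the C–Br bond is activated by the ortho acyl group and the carbonate base avoids amine addition to the propiolate.

**Step 11**
Reactants: 16 (aryl alkynoate / Z-β-silyl enone); 1 naphthalene-1,8-diol
Product: 19 spiropreussione B trimethylsilyl ether (tertiary O–SiMe3), via indenolate 17 (not isolated), via aryloxy dienone 18 (not isolated)
Conditions: 1 (1.05 equiv), KH (3.2 equiv), THF, −40 → 20 °C; AcOH, −78 °C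
Reagents that add atoms: none
Why: Proposed new method: the dipotassium salt of 1 adds to the alkynoate β-carbon (oxa-Michael), the allenolate attacks the neighbouring aryl ketone (5-(enolexo)-exo-trig aldol, five-membered ring on the phenalenone, first C–C bond) to give alkoxide 17, whose oxygen lies 1,4 to the cis C–Si bond, so that a 1,4-Brook (C(sp2)→O) silyl shift frees a (Z)-vinyl anion that expels 8-phenylmenthoxide from the adjacent ester (5-exo-trig acyl substitution, cyclopentenone ring, second C–C bond) to give 18, after which the remaining peri-naphthoxide closes the 1,3-dioxine by 6-exo-trig oxa-Michael addition and the dienolate is protonated on quenching. The closest known reaction types are Brook-mediated [3+2] annulations of β-silyl acryloyl systems with enolates, anion relay through alkoxide-triggered 1,4-silyl migration in (Z)-γ-silyl allylic alkoxides, conjugate addition/aldol (halo-aldol type) reactions of chiral propiolates and Parham-type acylation of vinyl anions by esters, and what is new is their coupling in one flask and the capture of the relayed vinyl anion by an ester. The carbinol centre is set in the aldol event, where the phenyl ring of the auxiliary covers one face of the allenolate, the ketone oxygen binds to the potassium of the enolate oxygen in a closed transition state, and C–C bond formation on the open face of the chosen enantiomer should give the carbinol configuration of the target. The ring-fusion CH is set last by protonation of the dienolate, which can only deliver the cis-fused bicyclo[3.3.0]octenone (H cis to OSiMe3). The step needs attack of the naphthoxide on the alkynoate and not on the enone, 1,2- and not 1,4-attack of the allenolate, and silicon cis to the carbinol carbon, which are secured by the β-silyl group shielding the enone terminus, by the five- versus seven-membered ring size, and by the Z geometry from step 7. All events before the acyl substitution are reversible, the medium holds no proton source (H2 is the only conjugate acid), and loss of the alkoxide makes the second C–C bond formation irreversible.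

**Step 12**
Reactants: 19 spiropreussione B trimethylsilyl ether
Product: 20 spiropreussione B
Conditions: HF·pyridine, THF, 0 °C
Reagents that add atoms: none
Why: Fluoride-mediated silyl ether cleavage under weakly acidic conditions should spare the base-sensitive β,β-dioxy ketone, the aryl ketal and both stereocentres.

**Compound list**
1 | naphthalene-1,8-diol | Oc1cccc2cccc(O)c12 | starting material
2 | 1,8-dimethoxynaphthalene | COc1cccc2cccc(OC)c12 | intermediate
3 | 3-chloropropanoyl chloride | O=C(Cl)CCCl | starting material
4 | 3-chloro-1-(4,5-dimethoxynaphthalen-1-yl)propan-1-one | COc1ccc(C(=O)CCCl)c2cccc(OC)c12 | intermediate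
5 | 6,7-dimethoxy-2,3-dihydro-1H-phenalen-1-one | O=C1CCc2ccc(OC)c3c(OC)ccc1c23 | intermediate
6 | 3-bromo-6,7-dimethoxy-1H-phenalene-2-carbaldehyde | BrC1=C(C=O)Cc2ccc(OC)c3c(OC)ccc1c23 | intermediate
7 | 3-bromo-6,7-dihydroxy-1H-phenalene-2-carbaldehyde (not isolated) | BrC1=C(C=O)Cc2ccc(O)c3c(O)ccc1c23 | intermediate
8 | 6-bromo-9-hydroxy-1-oxo-1H-phenalene-5-carbaldehyde | O=C1C=Cc2cc(C=O)c(Br)c3ccc(O)c1c23 | intermediate
9 | ethynyltrimethylsilane | C#C[Si](C)(C)C | starting material
10 | 6-bromo-9-hydroxy-5-[1-hydroxy-3-(trimethylsilyl)prop-2-yn-1-yl]-1H-phenalen-1-one (racemic carbinol) | O=C1C=Cc2cc(C(O)C#C[Si](C)(C)C)c(Br)c3ccc(O)c1c23 | intermediate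
11 | 6-bromo-9-hydroxy-5-[(2Z)-1-hydroxy-3-(trimethylsilyl)prop-2-en-1-yl]-1H-phenalen-1-one (racemic carbinol) | O=C1C=Cc2cc(C(O)/C=C\[Si](C)(C)C)c(Br)c3ccc(O)c1c23 | intermediate
12 | 6-bromo-9-hydroxy-5-[(2Z)-3-(trimethylsilyl)prop-2-enoyl]-1H-phenalen-1-one | O=C1C=Cc2cc(C(=O)/C=C\[Si](C)(C)C)c(Br)c3ccc(O)c1c23 | intermediate
13 | 8-phenylmenthol (one enantiomer; the structures do not show its hand) | OC1CC(C)CCC1C(C)(C)c1ccccc1 | starting material
14 | propiolic acid | C#CC(=O)O | starting material
15 | 8-phenylmenthyl prop-2-ynoate | C#CC(=O)OC1CC(C)CCC1C(C)(C)c1ccccc1 | intermediate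
16 | 8-phenylmenthyl 3-{9-hydroxy-1-oxo-5-[(2Z)-3-(trimethylsilyl)prop-2-enoyl]-1H-phenalen-6-yl}prop-2-ynoate | O=C1C=Cc2cc(C(=O)/C=C\[Si](C)(C)C)c(C#CC(=O)OC4CC(C)CCC4C(C)(C)c4ccccc4)c3ccc(O)c1c23 | intermediate
17 | indenol fused to the phenalenone: tertiary carbinol (spatial arrangement as in 20) bearing the (Z)-2-(trimethylsilyl)vinyl group, next to the C=C that carries the 8-phenylmenthyl ester and the 8-hydroxynaphthalen-1-yloxy group; tripotassium salt in the flask, drawn neutral (not isolated) | O=C1C=Cc2cc3c(c4ccc(O)c1c24)C(Oc1cccc2cccc(O)c12)=C(C(=O)OC1CC(C)CCC1C(C)(C)c1ccccc1)[C@]3(O)/C=C\[Si](C)(C)C | intermediate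
18 | cross-conjugated dienone: cyclopentenone closed, O–SiMe3 on the carbinol carbon, 8-hydroxynaphthalen-1-yloxy group on the exocyclic-to-enone C=C; dipotassium salt in the flask, drawn neutral (not isolated) | O=C1C=Cc2cc3c(c4ccc(O)c1c24)C(Oc1cccc2cccc(O)c12)=C1C(=O)C=C[C@]31O[Si](C)(C)C | intermediate
19 | spiropreussione B trimethylsilyl ether (cis-fused, H and OSiMe3 on the same face) | O=C1C=Cc2cc3c(c4ccc(O)c1c24)C1(Oc2cccc4cccc(c24)O1)[C@@H]1C(=O)C=C[C@]31O[Si](C)(C)C | intermediate
20 | spiropreussione B ((R)-carbinol carbon, (S)-ring-fusion CH) | O=C1C=Cc2cc3c(c4ccc(O)c1c24)C1(Oc2cccc4cccc(c24)O1)[C@@H]1C(=O)C=C[C@]31O | target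

**Total step count:** 12. **Longest linear sequence:** 11 (steps 1–8 and 10–12).

**Steps most likely to fail**

**1. Step 11.** The relayed vinyl anion may return by retro-Brook shift or be protonated faster than it attacks the hindered ester. The naphthoxide may add to the enone, and facial selectivity in the aldol event may be poor.

The fallback uses known chemistry, makes the two bonds one after the other at the aldehyde oxidation level, sets out from 10 and comes back at 20.
- 10 is oxidised with Dess–Martin periodinane to 6-bromo-9-hydroxy-5-[3-(trimethylsilyl)prop-2-ynoyl]-1H-phenalen-1-one F1.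
- Sonogashira coupling with 3,3-diethoxyprop-1-yne gives the alkynyl acetal F2.
- Aqueous acid frees the ynal F3.
- 1 with catalytic DABCO adds twice to the ynal and the enolate closes onto the ketone (double oxa-Michael/aldol) to give the racemic spiroketal hydroxy aldehyde F4.
- A cationic rhodium(I)–Tol-BINAP catalyst converts one enantiomer by intramolecular trans-hydroacylation of the 4-alkynal (kinetic resolution) into the α-silyl cyclopentenone F5.
- TBAF/AcOH removes the C-silyl group to give 20.

**2. Step 10.** Z→E isomerisation of the silyl enone by phosphine or copper may occur, as may conjugate addition of the phenalenolate to the propiolate or to the product.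

The fallback keeps the enone away from the coupling, sets out from 11 and comes back at 16.
- 11 is silylated (TESCl, imidazole) to the triethylsilyl ether F6.
- F6 is coupled with 15 to the aryl alkynoate F7.
- The silyl ether is cleaved with HF·pyridine to the allylic alcohol F8.
- F8 is oxidised at once with Dess–Martin periodinane/pyridine to 16.

**3. Step 3.** Ring closure may compete at the ortho position (five-membered ring), a methyl ether may be lost, or the vinyl ketone may oligomerise.

The fallback builds the C3 bridge from the other end, sets out from 2 and comes back at 5.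
- Vilsmeier–Haack formylation of 2 gives 4,5-dimethoxynaphthalene-1-carbaldehyde F9.
- Knoevenagel–Doebner condensation with malonic acid gives the acrylic acid F10.
- Hydrogenation over Pd/C gives the propanoic acid F11.
- Intramolecular Friedel–Crafts acylation (Eaton's reagent) at the peri position, para to the second methoxy group, gives 5.

**Further compounds**
F1 | step 11 | 6-bromo-9-hydroxy-5-[3-(trimethylsilyl)prop-2-ynoyl]-1H-phenalen-1-one | O=C1C=Cc2cc(C(=O)C#C[Si](C)(C)C)c(Br)c3ccc(O)c1c23
F2 | step 11 | 6-(3,3-diethoxyprop-1-yn-1-yl)-9-hydroxy-5-[3-(trimethylsilyl)prop-2-ynoyl]-1H-phenalen-1-one | O=C1C=Cc2cc(C(=O)C#C[Si](C)(C)C)c(C#CC(OCC)OCC)c3ccc(O)c1c23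
F3 | step 11 | 3-{9-hydroxy-1-oxo-5-[3-(trimethylsilyl)prop-2-ynoyl]-1H-phenalen-6-yl}prop-2-ynal | O=C1C=Cc2cc(C(=O)C#C[Si](C)(C)C)c(C#CC=O)c3ccc(O)c1c23
F4 | step 11 | racemic spiroketal hydroxy aldehyde (five-membered ring closed, C(OH)(C≡C–SiMe3) next to CH–CHO) | O=C1C=Cc2cc3c(c4ccc(O)c1c24)C1(Oc2cccc4cccc(c24)O1)C(C=O)C3(O)C#C[Si](C)(C)C
F5 | step 11 | spiropreussione B bearing SiMe3 on the enone α-carbon | O=C1C=Cc2cc3c(c4ccc(O)c1c24)C1(Oc2cccc4cccc(c24)O1)[C@@H]1C(=O)C([Si](C)(C)C)=C[C@]31O
F6 | step 10 | triethylsilyl ether of 11 | O=C1C=Cc2cc(C(O[Si](CC)(CC)CC)/C=C\[Si](C)(C)C)c(Br)c3ccc(O)c1c23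
F7 | step 10 | 8-phenylmenthyl aryl alkynoate with the carbinol as triethylsilyl ether | O=C1C=Cc2cc(C(O[Si](CC)(CC)CC)/C=C\[Si](C)(C)C)c(C#CC(=O)OC4CC(C)CCC4C(C)(C)c4ccccc4)c3ccc(O)c1c23
F8 | step 10 | 8-phenylmenthyl aryl alkynoate with the free (Z)-allylic alcohol | O=C1C=Cc2cc(C(O)/C=C\[Si](C)(C)C)c(C#CC(=O)OC4CC(C)CCC4C(C)(C)c4ccccc4)c3ccc(O)c1c23
F9 | step 3 | 4,5-dimethoxynaphthalene-1-carbaldehyde | COc1ccc(C=O)c2cccc(OC)c12
F10 | step 3 | (E)-3-(4,5-dimethoxynaphthalen-1-yl)prop-2-enoic acid | COc1ccc(/C=C/C(=O)O)c2cccc(OC)c12
F11 | step 3 | 3-(4,5-dimethoxynaphthalen-1-yl)propanoic acid | COc1ccc(CCC(=O)O)c2cccc(OC)c12
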